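The dioxane ring is closed by joining its two sp3 carbons, C-2 (CHMe) and C-3 (CHAr), each of which carries a ring oxygen and is therefore aldehyde-derived and electrophilic by nature. C-3 is benzylic to the trimethoxyphenyl ring and α to oxygen, so DDQ removes hydride from a simple benzyl ether CH2 to give an oxocarbenium ion; C-2 is made nucleophilic as the α-carbon of an aryloxyacetaldehyde enamine formed with a chiral amine. One operation thus forms the C-2–C-3 bond, the ring and both stereocentres from an acyclic catechol bis-ether; the formyl group is then reduced to methyl and a Heck reaction installs the propenal.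

Key step: step 5

Assumption: the sense of induction is taken from the usual steric-shielding model of diarylprolinol silyl ether enamines (electrophile enters anti to the diarylmethyl group), which predicts that the (R)-amine gives the (2S,3R)-aldehyde; the target is trans-(R,R) at the two ring carbons.

Step 1
Reactants: 1 5-bromo-2-hydroxy-3-methoxybenzaldehyde; 2 allyl bromide
Product: 3 2-(allyloxy)-5-bromo-3-methoxybenzaldehyde
Conditions: K2CO3, DMF, rt → 50 °C
Reagents that add atoms: none
Why: Williamson ether synthesis on the only phenol of 1 fixes this oxygen (flanked by OMe, para to Br) as the one that will carry the CHMe carbon.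

Step 2
Reactants: 3 2-(allyloxy)-5-bromo-3-methoxybenzaldehyde
Product: 5 2-(allyloxy)-5-bromo-3-methoxyphenol, via aryl formate 4 (not isolated)
Conditions: mCPBA (1.1 equiv), CH2Cl2, 0 °C → rt; then K2CO3 (10 mol %), MeOH, rt
Reagents that add atoms: 3-chloroperoxybenzoic acid (mCPBA), OOC(=O)c1cccc(Cl)c1
Why: Baeyer–Villiger (Dakin-type) oxidation, in which the electron-rich aryl group migrates to give the formate that base-catalysed methanolysis cleaves, should place the second phenol oxygen exactly where the formyl group stood, the electron-poor allyl alkene reacting more slowly with the peracid.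

Step 3
Reactants: 5 2-(allyloxy)-5-bromo-3-methoxyphenol; 6 3,4,5-trimethoxybenzyl chloride
Product: 7 2-(allyloxy)-5-bromo-1-methoxy-3-[(3,4,5-trimethoxybenzyl)oxy]benzene
Conditions: K2CO3, DMF, 60 °C
Reagents that add atoms: none
Why: Williamson ether synthesis installs the benzylic OCH2Ar carbon that becomes C-3 of the dioxane ring.

Step 4
Reactants: 7 2-(allyloxy)-5-bromo-1-methoxy-3-[(3,4,5-trimethoxybenzyl)oxy]benzene
Product: 9 2-{4-bromo-2-methoxy-6-[(3,4,5-trimethoxybenzyl)oxy]phenoxy}acetaldehyde, via diol 8 (not isolated)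
Conditions: OsO4 (2 mol %), NaIO4, 2,6-lutidine, dioxane/H2O 3:1, rt
Reagents that add atoms: sodium periodate, [Na+].[O-]I(=O)(=O)=O (terminal source of the carbonyl oxygen, delivered through OsO4); water, O
Why: Lemieux–Johnson oxidation, in which OsO4 dihydroxylates the only alkene and NaIO4 cleaves the glycol, should give the aryloxyacetaldehyde while the arenes, the aryl bromide and the benzyl ether stay intact in the lutidine-buffered medium.

Step 5
Reactants: 9 2-{4-bromo-2-methoxy-6-[(3,4,5-trimethoxybenzyl)oxy]phenoxy}acetaldehyde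
Product: 12 [(2R,3R)-6-bromo-8-methoxy-3-(3,4,5-trimethoxyphenyl)-2,3-dihydro-1,4-benzodioxin-2-yl]methanol, via oxocarbenium ion pair 10 (not isolated), via aldehyde 11 (not isolated)
Conditions: DDQ (1.1 equiv), 4 Å molecular sieves, ClCH2CH2Cl, 0 °C → rt; then (R)-2-[diphenyl(trimethylsilyloxy)methyl]pyrrolidine (20 mol %), PhCO2H (20 mol %), −20 °C; then NaBH4, MeOH, −20 → 0 °C
Reagents that add atoms: none
Why: DDQ abstracts hydride from the OCH2 group that is benzylic to the trimethoxyphenyl ring and α to the aryl ether oxygen, giving the (E)-oxocarbenium ion pair 10, and the amine added afterwards condenses with the aldehyde to an (E)-enamine whose α-carbon, the polarity-reversed future C-2, attacks the oxocarbenium carbon, the future C-3. The closest known reaction type is the DDQ-mediated enantioselective cross-dehydrogenative coupling of benzylic ethers with aldehydes under enamine catalysis, run here within one molecule. The dioxane ring closes in a 6-endo-trig mode at the oxocarbenium (its C=O+ bond lies inside the new ring) with the enamine double bond exocyclic (enolexo). The configuration at C-2 is set by the catalyst, whose diphenyl(silyloxy)methyl group shields one enamine face so that the (R)-amine should deliver the 2S aldehyde, and that at C-3 follows from a chair-like transition state in which the aryl group of the (E)-oxocarbenium and the iminium carbon are both pseudo-equatorial, which gives the trans ring. The step needs chemoselective oxidation of this one C–H bond, secured by its being the only position that is both benzylic and α to oxygen and by adding the amine only after DDQ is consumed, and it needs the epimerisable α-aryloxy aldehyde 11 to be frozen, which the NaBH4 reduction in the same flask to alcohol 12 (2R by the change in priorities, same geometry) should achieve.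

Step 6
Reactants: 12 [(2R,3R)-6-bromo-8-methoxy-3-(3,4,5-trimethoxyphenyl)-2,3-dihydro-1,4-benzodioxin-2-yl]methanol
Product: 14 (2R,3R)-7-bromo-5-methoxy-3-methyl-2-(3,4,5-trimethoxyphenyl)-2,3-dihydro-1,4-benzodioxine, via mesylate 13 (not isolated)
Conditions: MsCl, Et3N, THF, 0 °C; then LiEt3BH (3 equiv, THF), 0 °C → rt
Reagents that add atoms: none
Why: Sulfonylation of the primary alcohol followed by SN2 displacement of mesylate by hydride from LiEt3BH should turn CH2OH into CH3 at an exocyclic carbon, so neither ring stereocentre is touched and the aryl bromide is not reduced at this temperature.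

Step 7
Reactants: 14 (2R,3R)-7-bromo-5-methoxy-3-methyl-2-(3,4,5-trimethoxyphenyl)-2,3-dihydro-1,4-benzodioxine; 15 acrolein diethyl acetal
Product: 17 (E)-3-[(2R,3R)-8-methoxy-2-methyl-3-(3,4,5-trimethoxyphenyl)-2,3-dihydro-1,4-benzodioxin-6-yl]prop-2-enal, via diethyl acetal 16 (not isolated)
Conditions: Pd(OAc)2 (3 mol %), nBu4NOAc, K2CO3, KCl, DMF, 90 °C; then 2 M HCl, rt
Reagents that add atoms: water, O
Why: Heck reaction of the aryl bromide with acetal-masked acrolein, through syn-carbopalladation and syn-β-hydride elimination towards the benzylic hydrogen, should give the (E)-cinnamyl acetal, which dilute acid hydrolyses to the (E)-enal without affecting the benzodioxane stereocentres.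

Compound list
1 | 5-bromo-2-hydroxy-3-methoxybenzaldehyde | O=Cc1cc(Br)cc(OC)c1O | starting material
2 | allyl bromide (3-bromoprop-1-ene) | C=CCBr | starting material
3 | 2-(allyloxy)-5-bromo-3-methoxybenzaldehyde | C=CCOc1c(C=O)cc(Br)cc1OC | intermediate
4 | 2-(allyloxy)-5-bromo-3-methoxyphenyl formate | C=CCOc1c(OC=O)cc(Br)cc1OC | intermediate
5 | 2-(allyloxy)-5-bromo-3-methoxyphenol | C=CCOc1c(O)cc(Br)cc1OC | intermediate
6 | 3,4,5-trimethoxybenzyl chloride | COc1cc(CCl)cc(OC)c1OC | starting material
7 | 2-(allyloxy)-5-bromo-1-methoxy-3-[(3,4,5-trimethoxybenzyl)oxy]benzene | C=CCOc1c(OCc2cc(OC)c(OC)c(OC)c2)cc(Br)cc1OC | intermediate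
8 | 3-{4-bromo-2-methoxy-6-[(3,4,5-trimethoxybenzyl)oxy]phenoxy}propane-1,2-diol (racemic) | OCC(O)COc1c(OCc2cc(OC)c(OC)c(OC)c2)cc(Br)cc1OC | intermediate
9 | 2-{4-bromo-2-methoxy-6-[(3,4,5-trimethoxybenzyl)oxy]phenoxy}acetaldehyde | O=CCOc1c(OCc2cc(OC)c(OC)c(OC)c2)cc(Br)cc1OC | intermediate
10 | O-aryl (3,4,5-trimethoxyphenyl)methylidene oxocarbenium ion derived from 9, as its ion pair with the monoanion of 2,3-dichloro-5,6-dicyanohydroquinone | O=CCOc1c([O+]=Cc2cc(OC)c(OC)c(OC)c2)cc(Br)cc1OC.[O-]c1c(Cl)c(Cl)c(O)c(C#N)c1C#N | intermediate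
11 | (2S,3R)-6-bromo-8-methoxy-3-(3,4,5-trimethoxyphenyl)-2,3-dihydro-1,4-benzodioxine-2-carbaldehyde (trans) | COc1cc([C@H]2Oc3cc(Br)cc(OC)c3O[C@@H]2C=O)cc(OC)c1OC | intermediate
12 | [(2R,3R)-6-bromo-8-methoxy-3-(3,4,5-trimethoxyphenyl)-2,3-dihydro-1,4-benzodioxin-2-yl]methanol (trans) | COc1cc([C@H]2Oc3cc(Br)cc(OC)c3O[C@@H]2CO)cc(OC)c1OC | intermediate
13 | [(2R,3R)-6-bromo-8-methoxy-3-(3,4,5-trimethoxyphenyl)-2,3-dihydro-1,4-benzodioxin-2-yl]methyl methanesulfonate | COc1cc([C@H]2Oc3cc(Br)cc(OC)c3O[C@@H]2COS(C)(=O)=O)cc(OC)c1OC | intermediate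
14 | (2R,3R)-7-bromo-5-methoxy-3-methyl-2-(3,4,5-trimethoxyphenyl)-2,3-dihydro-1,4-benzodioxine (trans) | COc1cc([C@H]2Oc3cc(Br)cc(OC)c3O[C@@H]2C)cc(OC)c1OC | intermediate
15 | acrolein diethyl acetal (3,3-diethoxyprop-1-ene) | C=CC(OCC)OCC | starting material
16 | (2R,3R)-7-[(E)-3,3-diethoxyprop-1-en-1-yl]-5-methoxy-3-methyl-2-(3,4,5-trimethoxyphenyl)-2,3-dihydro-1,4-benzodioxine | COc1cc([C@H]2Oc3cc(/C=C/C(OCC)OCC)cc(OC)c3O[C@@H]2C)cc(OC)c1OC | intermediate
17 | (E)-3-[(2R,3R)-8-methoxy-2-methyl-3-(3,4,5-trimethoxyphenyl)-2,3-dihydro-1,4-benzodioxin-6-yl]prop-2-enal | COc1cc([C@H]2Oc3cc(/C=C/C=O)cc(OC)c3O[C@@H]2C)cc(OC)c1OC | target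

Total step count: 7. Longest linear sequence: 7 steps (from 1).

Steps most likely to fail

Step 5. Hydride abstraction from the trimethoxybenzyl aryl ether may be slower than oxidation of the amine by residual DDQ, the oxocarbenium may be hydrolysed with loss of the benzyl group, and facial control in the ring closure may be incomplete. The fallback keeps the same ring closure but releases the cation by acid ionisation of an acetal instead of C–H oxidation; it sets out from 5 and comes back at 11 and then 12. 3,4,5-Trimethoxybenzaldehyde is converted (HC(OMe)3, cat. TsOH, MeOH) into 3,4,5-trimethoxybenzaldehyde dimethyl acetal F1, and this (AcCl, cat. ZnBr2, CH2Cl2) into 5-[chloro(methoxy)methyl]-1,2,3-trimethoxybenzene F2. Phenol 5 is alkylated with F2 (iPr2NEt, CH2Cl2, 0 °C) to the mixed O-aryl O-methyl acetal 2-(allyloxy)-5-bromo-1-methoxy-3-[methoxy(3,4,5-trimethoxyphenyl)methoxy]benzene F3. Lemieux–Johnson cleavage (OsO4 cat., NaIO4, 2,6-lutidine) through 3-{4-bromo-2-methoxy-6-[methoxy(3,4,5-trimethoxyphenyl)methoxy]phenoxy}propane-1,2-diol F4 should give 2-{4-bromo-2-methoxy-6-[methoxy(3,4,5-trimethoxyphenyl)methoxy]phenoxy}acetaldehyde F5. The trifluoroacetate salt of the same (R)-amine (CH2Cl2, 4 Å molecular sieves, −20 °C) should then ionise the acetal with loss of methanol to the oxocarbenium trifluoroacetate F6 and form the enamine (an SN1-type enamine α-alkylation); cyclisation gives 11, which NaBH4 reduces in the flask to 12.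

Step 7. Oxidative addition of the electron-rich aryl bromide may be sluggish, and β-hydride elimination towards the acetal carbon would divert material to the saturated ester. The fallback sets out from 14 and comes back at 17: bromine–lithium exchange (n-BuLi, THF, −78 °C) gives the aryllithium F7, and a DMF quench gives (2R,3R)-8-methoxy-2-methyl-3-(3,4,5-trimethoxyphenyl)-2,3-dihydro-1,4-benzodioxine-6-carbaldehyde F8. A Wittig reaction of F8 with (triphenylphosphoranylidene)acetaldehyde (toluene, 80 °C) should then give the (E)-enal 17.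

Step 6. Hydride may attack sulfur and return the alcohol, or the displacement at the β-branched, β-oxygenated primary carbon may stall. The fallback replaces the ionic displacement by a radical reduction; it sets out from 12 and comes back at 14. Appel iodination (I2, PPh3, imidazole, CH2Cl2) gives (2S,3R)-6-bromo-2-(iodomethyl)-8-methoxy-3-(3,4,5-trimethoxyphenyl)-2,3-dihydro-1,4-benzodioxine F9. Reduction with Bu3SnH (Et3B/air, toluene, rt, high concentration) should give 14, because iodine abstraction from the alkyl iodide is far faster than bromine abstraction from the arene, and hydrogen transfer should outrun loss of aryloxyl from the primary radical.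

Further compounds
F1 | step 5 | 3,4,5-trimethoxybenzaldehyde dimethyl acetal | COC(OC)c1cc(OC)c(OC)c(OC)c1
F2 | step 5 | 5-[chloro(methoxy)methyl]-1,2,3-trimethoxybenzene (racemic) | COC(Cl)c1cc(OC)c(OC)c(OC)c1
F3 | step 5 | 2-(allyloxy)-5-bromo-1-methoxy-3-[methoxy(3,4,5-trimethoxyphenyl)methoxy]benzene (racemic) | C=CCOc1c(OC(OC)c2cc(OC)c(OC)c(OC)c2)cc(Br)cc1OC
F4 | step 5 | 3-{4-bromo-2-methoxy-6-[methoxy(3,4,5-trimethoxyphenyl)methoxy]phenoxy}propane-1,2-diol (mixture of diastereomers) | OCC(O)COc1c(OC(OC)c2cc(OC)c(OC)c(OC)c2)cc(Br)cc1OC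
F5 | step 5 | 2-{4-bromo-2-methoxy-6-[methoxy(3,4,5-trimethoxyphenyl)methoxy]phenoxy}acetaldehyde (racemic) | O=CCOc1c(OC(OC)c2cc(OC)c(OC)c(OC)c2)cc(Br)cc1OC
F6 | step 5 | oxocarbenium ion of 10 as its trifluoroacetate | O=CCOc1c([O+]=Cc2cc(OC)c(OC)c(OC)c2)cc(Br)cc1OC.[O-]C(=O)C(F)(F)F
F7 | step 7 | [(2R,3R)-8-methoxy-2-methyl-3-(3,4,5-trimethoxyphenyl)-2,3-dihydro-1,4-benzodioxin-6-yl]lithium | COc1cc([C@H]2Oc3cc([Li])cc(OC)c3O[C@@H]2C)cc(OC)c1OC
F8 | step 7 | (2R,3R)-8-methoxy-2-methyl-3-(3,4,5-trimethoxyphenyl)-2,3-dihydro-1,4-benzodioxine-6-carbaldehyde | COc1cc([C@H]2Oc3cc(C=O)cc(OC)c3O[C@@H]2C)cc(OC)c1OC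
F9 | step 6 | (2S,3R)-6-bromo-2-(iodomethyl)-8-methoxy-3-(3,4,5-trimethoxyphenyl)-2,3-dihydro-1,4-benzodioxine | COc1cc([C@H]2Oc3cc(Br)cc(OC)c3O[C@@H]2CI)cc(OC)c1OC
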